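## Structural features

The target (C40H54O3, carotenoid numbering throughout) is an unsymmetrical carotenoid in which a C8 ketone is conjugated to eight E double bonds (C9=C10 to C7'=C8') bearing methyls at C9, C13, C13' and C9'. The left end is a cyclohexane (C1–C6) with a gem-dimethyl carbon C1, a secondary carbinol C3 (S), an exocyclic methylene C5=C18 and a tertiary carbinol C6 (R) that carries C7H2–C8(=O). O6/C7/C8=O thus form a tertiary, allylic β-hydroxy ketone; O3 and O6 are cis (1,4) and C7 is trans to O3. The right end is a 2,6,6-trimethylcyclohexa-2,4-dienyl ring whose only sp3 methine, C6' (S), joins ring and chain and sits between the quaternary C1' and the ring diene C5'=C4'–C3'=C2'. C3 and C6 share a ring and can be related by substrate control, whereas C6' is more than twenty bonds away and must be set absolutely. Fragile are the β-ketol (retro-aldol, dehydration, ionisation in acid), the doubly allylic H-6' (base moves the ring diene into conjugation with the chain and erases the centre, heat allows 1,5-H shifts) and the polyene (light, oxygen, acid, E/Z drift). The real difficulty lies in the two end groups and most of all in C6': no purchasable building block carries it, and it has to be created next to a quaternary carbon. The key step exploits the fact that C4' is para to C1': with C4' as a carbonyl the ring becomes achiral 4,4-dimethylcyclohexa-2,5-dienone, whose equivalent β-carbons (C6'/C2') have enantiotopic faces, so C6'–C7' is the retron of a catalyst-controlled conjugate addition of the C7'–C11' chain.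

## Logic of the disconnections

31 is cut at C11=C12 into 29 and the ylide 30 made from 17. This double bond lies between the halves, and cutting there puts the base-sensitive β-ketol on the electrophile and the ylide on the robust polyene. Gain: C40 becomes C15 + C25, each with one end group. Demand: olefination at the aldehyde of 29 beside its C8 ketone and free hydroxyls, and E geometry at C11=C12.

17 is traced through 16 to 15, and 15 is cut at C11'=C12' into 13 and the ylide 14 made from 12. Because 13 is symmetrical, the C12'–C12 section with three E double bonds is bought. Gain: C25 becomes C15 + C10. Demand: mono-olefination of a dialdehyde and E geometry at C11'=C12'.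

12 is traced through 11 and 10 to 9, 7 and 5. The C4'=C5' bond of the ring diene is cut back to a C4' ketone (enol triflate reduction) and the C5'–C18' bond to an enolate methylation. Reason: with C4' as carbonyl and C5' unsubstituted, the ring of 5 is one conjugate addition away from a symmetrical dienone. Gain: the labile ring diene appears only after C6' is in place. Demand: enolisation toward C5' only (assured, since C1' is quaternary and C3' vinylic) and a hydride source that does not migrate the diene.

Key disconnection: 5 is cut at C6'–C7' into 3 and the C6 unit 2 (used as 4). C6' is a β-carbon of 3 and C7' the terminus of an alkyne-derived dienyl metal. Gain: an achiral C8 ring and an achiral C6 chain give the C14 core, and the isolated stereocentre is set in the same event. Demand: enantioface control at a β-carbon flanked by C1', mono-addition, retention of E geometry.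

29 is traced through 28 and 26 to 25. C8=O and C7H2 are cut back to a C7≡C8 alkyne (hydrosilylation/oxidation as aldol surrogate), which avoids a ketone–ketone aldol at C6–C7. Demand: silicon on C8, distal to the C6 hydroxyl, and an oxidation that spares the new enone.

25 is traced to 24 and 23. The C6–O bond and the C5=C18 methylene are cut back to the syn 5,6-epoxide and then to the C5=C6 alkene. Reason: C3 is bought and relays to C6 through a hydroxyl-directed epoxidation; because C7 is sp-hybridised, the only β-hydrogens of the epoxide are on C18 and C4, so base-induced opening must leave oxygen on C6. Demand: oxygen delivery syn to O3 and proton removal from C18 in preference to C4.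

23 is traced through 22 to 21 and 2 (cut C6–C7, sp2–sp coupling), and 21 through 19 to 18. The same C6 unit 2 serves both halves; 18 supplies C1–C6, C16–C18 and the C3 centre. Demand: enolisation toward C5 only (C1 is quaternary).

2 comes from 1 by silylation.

## Other disconnections considered

Alternative 1: The first plan to come to mind cuts only C11=C12 and C11'=C12' (C15 + C10 + C15 double Wittig) and takes the right-hand C15 salt from the ionone pool. (R)-α-Ionone A1 would be oxidised at C3' and eliminated to the dienone A2 before chain extension; the forward key step is the Wittig union with 13. The chosen plan keeps these olefinations as tactics but is preferred on three grounds. Structure: A1 is not an article of commerce as one enantiomer and would need resolution, so C6' is not solved. Mechanism: a C3' ketone makes H-6' a vinylogous α-proton and a C3' leaving group puts a cation two carbons from it, so racemisation and elimination into conjugation with the chain would compete with formation of A2. Step economy: three to four extra operations on the most fragile ring.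

Alternative 2: Cut the ring bond C1'–C6'. Thermal disrotatory 6π-electrocyclisation of the (4Z)-trienal A3 would close the right-hand ring to aldehyde A4, to be extended at C7'. An achiral triene offers no handle for torquoselectivity, so C6' would form racemic. A4 is an α-stereogenic β,γ-unsaturated aldehyde expected to tautomerise into conjugation faster than it can be olefinated, and closure onto a gem-dimethyl terminus needs heat. The chosen conjugate addition sets C6' under catalyst control at a carbon that is only β to a carbonyl.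

Alternative 3: Cut C3–O and C6–O together. [4+2] cycloaddition of singlet oxygen to the ring diene of safranal A5 (or a C7-homologated relative) would give endoperoxide A6, and O–O reduction would deliver the cis-3,6-diol in one event. This uses the cis-1,4 relation directly, but both faces of the achiral diene are equivalent, so A6 is racemic. The cycloaddition also leaves the double bond at C4=C5; moving it to C5=C18 is contra-thermodynamic. C7 arrives as an aldehyde carbon, two adjustments away from C7H2–C8(=O). The chosen plan reaches the same cis relation by relay from a purchased C3 centre and forms the exocyclic alkene directly.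

Key step: step 2

Assumption: 1, 3, 13 and 18 are taken as catalogue compounds, the target is taken as (3S,6R,6'S)/all-E as encoded in the SMILES, and the sense of induction in step 2 follows the accepted model for cyclohex-2-enone and would be confirmed by correlation.

## Steps

Step 1
Reactants: 1 (2E)-3-methylpent-2-en-4-yn-1-ol
Product: 2 tert-butyl(dimethyl){[(2E)-3-methylpent-2-en-4-yn-1-yl]oxy}silane
Conditions: TBSCl, imidazole, CH2Cl2, 0 °C to rt
Reagents that add atoms: tert-butyldimethylsilyl chloride, CC(C)(C)[Si](C)(C)Cl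
Why: Standard silylation of a primary allylic alcohol; the ether protects the hydroxyl against the borane, enolate and amide bases used later, and no stereocentre is involved.

Step 2
Reactants: 2 tert-butyl(dimethyl){[(2E)-3-methylpent-2-en-4-yn-1-yl]oxy}silane; 3 4,4-dimethylcyclohexa-2,5-dien-1-one
Product: 5 (5R)-5-[(1E,3E)-5-{[tert-butyl(dimethyl)silyl]oxy}-3-methylpenta-1,3-dien-1-yl]-4,4-dimethylcyclohex-2-en-1-one, via dienyl catecholboronate 4 (not isolated)
Conditions: 2 (2.5 equiv), catecholborane, 70 °C; then 3, Rh(acac)(C2H4)2 (3 mol %), (R)-BINAP (3.3 mol %), Et3N, dioxane/H2O 10:1, 60–100 °C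
Reagents that add atoms: none
Why: syn-Hydroboration of the terminal alkyne of 2 gives the (E,E)-dienylboronate 4; boron-to-rhodium transmetalation forms a dienyl–Rh(I)/(R)-BINAP species, one C=C of 3 coordinates and inserts into the Rh–C bond to make C6'–C7' and an oxa-π-allyl rhodium enolate, and water protonates the enolate to release 5 and Rh–OH for the next turnover. The closest known reaction type is the Hayashi–Miyaura rhodium-catalysed asymmetric 1,4-addition of alkenylboron reagents to cyclic enones, including desymmetrising additions to 4,4-disubstituted cyclohexa-2,5-dienones. No ring is closed; the step is an intermolecular ring-to-chain union. The only new stereocentre, C6', is set by the ligand: the two β-carbons of 3 are interchanged by the C2 axis through C1'/C4' and its two faces by the ring plane, so face selection at either β-carbon is the enantio-determining event, and by the accepted quadrant model for cyclohex-2-enone the (R)-diphosphine should give 5R, which maps onto 6'S of the target. The step needs 1,4- over 1,2-addition (inherent to Rh–alkenyl insertion), retention of E geometry (transmetalation and insertion retain configuration at the alkenyl carbon) and mono-addition, which should follow because cross-conjugated 3 is a better acceptor than enone 5, whose remaining β-carbon C2' is now shielded by C1' and the new substituent. The quaternary C1' also excludes dienone–phenol aromatisation and γ-deprotonation under the basic aqueous conditions. The accepted risk is slow insertion next to C1'; it pays because one operation turns two achiral commercial pieces into the C14 core of the right half with C6' set.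

Step 3
Reactants: 5 (5R)-5-[(1E,3E)-5-{[tert-butyl(dimethyl)silyl]oxy}-3-methylpenta-1,3-dien-1-yl]-4,4-dimethylcyclohex-2-en-1-one
Product: 7 (5S,6RS)-5-[(1E,3E)-5-{[tert-butyl(dimethyl)silyl]oxy}-3-methylpenta-1,3-dien-1-yl]-4,4,6-trimethylcyclohex-2-en-1-one, via lithium dienolate 6 (not isolated)
Conditions: LDA, THF, −78 °C; MeI, DMPU, −78 to −30 °C
Reagents that add atoms: iodomethane, CI
Why: Kinetic α'-deprotonation of a 4,4-disubstituted cyclohexenone (the γ-position is quaternary, so only the cross-conjugated dienolate can form) followed by enolate C-methylation installs C18'. C6' is β to the carbonyl and cannot epimerise (its descriptor changes from R to S by CIP priority only); the new C5' centre forms as a mixture and is erased in step 4.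

Step 4
Reactants: 7 (5S,6RS)-5-[(1E,3E)-5-{[tert-butyl(dimethyl)silyl]oxy}-3-methylpenta-1,3-dien-1-yl]-4,4,6-trimethylcyclohex-2-en-1-one
Product: 9 (3R)-3-[(1E,3E)-5-{[tert-butyl(dimethyl)silyl]oxy}-3-methylpenta-1,3-dien-1-yl]-2,4,4-trimethylcyclohexa-1,5-dien-1-yl trifluoromethanesulfonate, via potassium dienolate 8 (not isolated)
Conditions: KHMDS, THF, −78 °C; PhNTf2, −78 to 0 °C
Reagents that add atoms: N-phenylbis(trifluoromethanesulfonimide), O=S(=O)(N(c1ccccc1)S(=O)(=O)C(F)(F)F)C(F)(F)F
Why: C5'–H is the only enolisable position left, so enolate O-sulfonylation gives the 2-triflyloxy-1,3-diene regiospecifically with the future C4'=C5' bond in place. C6' is not acidic here (the R descriptor is a CIP change only).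

Step 5
Reactants: 9 (3R)-3-[(1E,3E)-5-{[tert-butyl(dimethyl)silyl]oxy}-3-methylpenta-1,3-dien-1-yl]-2,4,4-trimethylcyclohexa-1,5-dien-1-yl trifluoromethanesulfonate
Product: 10 tert-butyl(dimethyl){[(2E,4E)-3-methyl-5-[(1S)-2,6,6-trimethylcyclohexa-2,4-dien-1-yl]penta-2,4-dien-1-yl]oxy}silane
Conditions: Pd(OAc)2 (5 mol %), PPh3, Bu3N, HCO2H, DMF, 40 °C
Reagents that add atoms: none
Why: Palladium-catalysed formate reduction of an enol triflate: oxidative addition, formate exchange, decarboxylation and C–H reductive elimination replace OTf by H without moving the double bonds, giving the C2'=C3'–C4'=C5' ring diene. C6' is untouched; low temperature limits palladium hydride re-addition.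

Step 6
Reactants: 10 tert-butyl(dimethyl){[(2E,4E)-3-methyl-5-[(1S)-2,6,6-trimethylcyclohexa-2,4-dien-1-yl]penta-2,4-dien-1-yl]oxy}silane
Product: 11 (2E,4E)-3-methyl-5-[(1S)-2,6,6-trimethylcyclohexa-2,4-dien-1-yl]penta-2,4-dien-1-ol
Conditions: TBAF, THF, 0 °C
Reagents that add atoms: none
Why: Fluoride cleaves the primary allylic silyl ether; the near-neutral conditions at 0 °C leave the doubly allylic C6'–H and the ring diene alone.

Step 7
Reactants: 11 (2E,4E)-3-methyl-5-[(1S)-2,6,6-trimethylcyclohexa-2,4-dien-1-yl]penta-2,4-dien-1-ol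
Product: 12 {(2E,4E)-3-methyl-5-[(1S)-2,6,6-trimethylcyclohexa-2,4-dien-1-yl]penta-2,4-dien-1-yl}(triphenyl)phosphonium bromide
Conditions: PPh3·HBr, MeOH, 0 °C to rt
Reagents that add atoms: triphenylphosphine hydrobromide, Br.c1ccc(cc1)P(c1ccccc1)c1ccccc1
Why: Standard conversion of an allylic alcohol into a C15 Wittig salt: the pentadienyl cation is captured by PPh3 at the terminal carbon C11', which keeps the diene conjugated. One equivalent of acid at low temperature limits proton loss from C6'.

Step 8
Reactants: 12 {(2E,4E)-3-methyl-5-[(1S)-2,6,6-trimethylcyclohexa-2,4-dien-1-yl]penta-2,4-dien-1-yl}(triphenyl)phosphonium bromide; 13 (2E,4E,6E)-2,7-dimethylocta-2,4,6-trienedial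
Product: 15 (2E,4E,6E,8E,10E,12E)-2,7,11-trimethyl-13-[(1S)-2,6,6-trimethylcyclohexa-2,4-dien-1-yl]trideca-2,4,6,8,10,12-hexaenal, via phosphorus ylide 14 (not isolated)
Conditions: NaOMe, MeOH/CH2Cl2, 0 °C; 13 (3 equiv), 0 °C to rt; then I2 (cat.), CH2Cl2, rt, daylight
Reagents that add atoms: none
Why: Wittig reaction of a semi-stabilised allylic ylide with an excess of the symmetrical dialdehyde should stop at mono-olefination, because the product aldehyde is a longer vinylogous, less electrophilic carbonyl. The E/Z mixture at C11'=C12' should equilibrate to all-E under iodine catalysis.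

Step 9
Reactants: 15 (2E,4E,6E,8E,10E,12E)-2,7,11-trimethyl-13-[(1S)-2,6,6-trimethylcyclohexa-2,4-dien-1-yl]trideca-2,4,6,8,10,12-hexaenal
Product: 16 (2E,4E,6E,8E,10E,12E)-2,7,11-trimethyl-13-[(1S)-2,6,6-trimethylcyclohexa-2,4-dien-1-yl]trideca-2,4,6,8,10,12-hexaen-1-ol
Conditions: NaBH4, MeOH/THF, 0 °C
Reagents that add atoms: none
Why: Chemoselective 1,2-reduction of the polyenal by borohydride; no stereocentre or double bond is affected.

Step 10
Reactants: 16 (2E,4E,6E,8E,10E,12E)-2,7,11-trimethyl-13-[(1S)-2,6,6-trimethylcyclohexa-2,4-dien-1-yl]trideca-2,4,6,8,10,12-hexaen-1-ol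
Product: 17 {(2E,4E,6E,8E,10E,12E)-2,7,11-trimethyl-13-[(1S)-2,6,6-trimethylcyclohexa-2,4-dien-1-yl]trideca-2,4,6,8,10,12-hexaen-1-yl}(triphenyl)phosphonium bromide
Conditions: PPh3·HBr, MeOH/CH2Cl2, 0 °C to rt
Reagents that add atoms: triphenylphosphine hydrobromide, Br.c1ccc(cc1)P(c1ccccc1)c1ccccc1
Why: Same allylic alcohol-to-phosphonium conversion as step 7; the polyenyl cation is captured at the terminal carbon C12, which preserves the full conjugation.

Step 11
Reactants: 18 (4R,6R)-4-hydroxy-2,2,6-trimethylcyclohexan-1-one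
Product: 19 (4R,6R)-2,2,6-trimethyl-4-[(triethylsilyl)oxy]cyclohexan-1-one
Conditions: TESCl, imidazole, CH2Cl2, 0 °C
Reagents that add atoms: chlorotriethylsilane, CC[Si](Cl)(CC)CC
Why: Silylation of the secondary alcohol that carries the purchased C3 centre; TES is chosen so that it can later be removed in the presence of the primary TBS ether.

Step 12
Reactants: 19 (4R,6R)-2,2,6-trimethyl-4-[(triethylsilyl)oxy]cyclohexan-1-one
Product: 21 (4R)-2,6,6-trimethyl-4-[(triethylsilyl)oxy]cyclohex-1-en-1-yl trifluoromethanesulfonate, via lithium enolate 20 (not isolated)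
Conditions: LDA, THF, −78 to 0 °C; PhNTf2, 0 °C to rt
Reagents that add atoms: N-phenylbis(trifluoromethanesulfonimide), O=S(=O)(N(c1ccccc1)S(=O)(=O)C(F)(F)F)C(F)(F)F
Why: Only C5 carries an enolisable hydrogen (C1 is quaternary), so enolate O-triflation gives the tetrasubstituted enol triflate regiospecifically. The C5 centre of 18 is erased and C3 is untouched.

Step 13
Reactants: 21 (4R)-2,6,6-trimethyl-4-[(triethylsilyl)oxy]cyclohex-1-en-1-yl trifluoromethanesulfonate; 2 tert-butyl(dimethyl){[(2E)-3-methylpent-2-en-4-yn-1-yl]oxy}silane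
Product: 22 tert-butyl(dimethyl){[(2E)-3-methyl-5-{(4R)-2,6,6-trimethyl-4-[(triethylsilyl)oxy]cyclohex-1-en-1-yl}pent-2-en-4-yn-1-yl]oxy}silane
Conditions: Pd(PPh3)4 (5 mol %), CuI (10 mol %), i-Pr2NH, THF, rt to 40 °C
Reagents that add atoms: none
Why: Sonogashira coupling of the enol triflate with the terminal alkyne forms the C6–C7 sp2–sp bond and brings in C7–C11 with the E C9=C10 bond. Both silyl ethers tolerate the amine/Cu/Pd conditions.

Step 14
Reactants: 22 tert-butyl(dimethyl){[(2E)-3-methyl-5-{(4R)-2,6,6-trimethyl-4-[(triethylsilyl)oxy]cyclohex-1-en-1-yl}pent-2-en-4-yn-1-yl]oxy}silane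
Product: 23 (1R)-4-[(3E)-5-{[tert-butyl(dimethyl)silyl]oxy}-3-methylpent-3-en-1-yn-1-yl]-3,5,5-trimethylcyclohex-3-en-1-ol
Conditions: PPTS (0.2 equiv), MeOH/CH2Cl2, 0 °C
Reagents that add atoms: none
Why: Acid-catalysed methanolysis removes the secondary TES ether much faster than the primary TBS ether, freeing the C3 hydroxyl as the directing group for step 15.

Step 15
Reactants: 23 (1R)-4-[(3E)-5-{[tert-butyl(dimethyl)silyl]oxy}-3-methylpent-3-en-1-yn-1-yl]-3,5,5-trimethylcyclohex-3-en-1-ol
Product: 24 (1S,3S,6S)-6-[(3E)-5-{[tert-butyl(dimethyl)silyl]oxy}-3-methylpent-3-en-1-yn-1-yl]-1,5,5-trimethyl-7-oxabicyclo[4.1.0]heptan-3-ol (syn-epoxide; 3S,5S,6S in carotenoid numbering)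
Conditions: VO(acac)2 (5 mol %), t-BuOOH (decane, 1.5 equiv), CH2Cl2, 0 °C to rt
Reagents that add atoms: tert-butyl hydroperoxide, CC(C)(C)OO
Why: Vanadium-catalysed hydroxyl-directed epoxidation of a homoallylic cyclohexenol: the vanadate ester of the pseudo-axial C3–OH delivers the peroxide oxygen to the C5=C6 face on its own side, which sets C5 and C6 together with O cis to O3. The undirected C9=C10 alkene and the alkyne should not react.

Step 16
Reactants: 24 (1S,3S,6S)-6-[(3E)-5-{[tert-butyl(dimethyl)silyl]oxy}-3-methylpent-3-en-1-yn-1-yl]-1,5,5-trimethyl-7-oxabicyclo[4.1.0]heptan-3-ol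
Product: 25 (1R,4S)-1-[(3E)-5-{[tert-butyl(dimethyl)silyl]oxy}-3-methylpent-3-en-1-yn-1-yl]-2,2-dimethyl-6-methylidenecyclohexane-1,4-diol
Conditions: LDA (4 equiv), Et2O/hexanes, 0 °C to rt
Reagents that add atoms: none
Why: Base-induced syn-β-elimination of an epoxide to an allylic alcohol: C7 is sp-hybridised and C1 quaternary, so the only β-hydrogens are on C18 and C4, both on C5, and removal of either breaks C5–O and leaves O on C6 with its configuration. The hindered amide should prefer the methyl hydrogens and give the exocyclic C5=C18 alkene; excess base covers the free C3–OH.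

Step 17
Reactants: 25 (1R,4S)-1-[(3E)-5-{[tert-butyl(dimethyl)silyl]oxy}-3-methylpent-3-en-1-yn-1-yl]-2,2-dimethyl-6-methylidenecyclohexane-1,4-diol
Product: 26 (1R,4S)-1-[(1Z,3E)-2-[benzyl(dimethyl)silyl]-5-{[tert-butyl(dimethyl)silyl]oxy}-3-methylpenta-1,3-dien-1-yl]-2,2-dimethyl-6-methylidenecyclohexane-1,4-diol
Conditions: [Cp*Ru(MeCN)3]PF6 (3 mol %), BnMe2SiH (1.3 equiv), acetone, 0 °C to rt
Reagents that add atoms: benzyldimethylsilane, C[SiH](C)Cc1ccccc1
Why: Ruthenium-catalysed trans-hydrosilylation of a propargylic alcohol places silicon on the alkyne carbon distal to the hydroxyl (C8) and hydrogen on C7, and tolerates alkenes and free hydroxyls. The (Z)-vinylsilane is a masked C8 ketone.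

Step 18
Reactants: 26 (1R,4S)-1-[(1Z,3E)-2-[benzyl(dimethyl)silyl]-5-{[tert-butyl(dimethyl)silyl]oxy}-3-methylpenta-1,3-dien-1-yl]-2,2-dimethyl-6-methylidenecyclohexane-1,4-diol
Product: 28 (3E)-1-[(1R,4S)-1,4-dihydroxy-2,2-dimethyl-6-methylidenecyclohexyl]-5-hydroxy-3-methylpent-3-en-2-one, via spiro oxasilole 27 (not isolated)
Conditions: TBAF (3 equiv), THF, 0 °C to rt; then KHCO3, H2O2 (30 %), MeOH, 0 °C
Reagents that add atoms: hydrogen peroxide, OO
Why: Tamao–Fleming oxidation: fluoride removes the benzyl group from silicon with closure onto the C6 oxygen (and cleaves the primary TBS ether), and peroxide then oxidises the C8–Si bond to the enol, which tautomerises to the C8 ketone. Overall the alkyne is hydrated in the aldol sense without a ketone–ketone aldol; bicarbonate buffering at 0 °C limits peroxide attack on the new enone.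

Step 19
Reactants: 28 (3E)-1-[(1R,4S)-1,4-dihydroxy-2,2-dimethyl-6-methylidenecyclohexyl]-5-hydroxy-3-methylpent-3-en-2-one
Product: 29 (2E)-5-[(1R,4S)-1,4-dihydroxy-2,2-dimethyl-6-methylidenecyclohexyl]-3-methyl-4-oxopent-2-enal
Conditions: MnO2 (activated, excess), CH2Cl2, rt
Reagents that add atoms: none
Why: Manganese dioxide oxidises only the primary allylic alcohol; the secondary C3 and tertiary C6 hydroxyls are not allylic carbinols with an oxidisable C–H and remain.

Step 20
Reactants: 17 {(2E,4E,6E,8E,10E,12E)-2,7,11-trimethyl-13-[(1S)-2,6,6-trimethylcyclohexa-2,4-dien-1-yl]trideca-2,4,6,8,10,12-hexaen-1-yl}(triphenyl)phosphonium bromide; 29 (2E)-5-[(1R,4S)-1,4-dihydroxy-2,2-dimethyl-6-methylidenecyclohexyl]-3-methyl-4-oxopent-2-enal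
Product: 31 (3S,6R,6'S)-3,6-dihydroxy-5,18,2',3'-tetradehydro-5,6,7,8-tetrahydro-β,ε-caroten-8-one, via C25 phosphorus ylide 30 (not isolated)
Conditions: 17, NaHMDS (1.0 equiv), THF, −78 °C; then 29, −78 to 0 °C; then I2 (cat.), CH2Cl2, rt, diffuse light, argon
Reagents that add atoms: none
Why: Wittig reaction: the preformed polyenyl ylide should attack the highly electrophilic aldehyde of 29 far faster than its hindered C8 ketone, and one equivalent of non-nucleophilic base at −78 °C spares the β-ketol. Iodine-catalysed equilibration should convert the 11Z isomer into the all-E target; no stereocentre is touched.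

## Compound list

1 | (2E)-3-methylpent-2-en-4-yn-1-ol | C#C/C(C)=C/CO | starting material
2 | tert-butyl(dimethyl){[(2E)-3-methylpent-2-en-4-yn-1-yl]oxy}silane | C#C/C(C)=C/CO[Si](C)(C)C(C)(C)C | intermediate
3 | 4,4-dimethylcyclohexa-2,5-dien-1-one | CC1(C)C=CC(=O)C=C1 | starting material
4 | 2-[(1E,3E)-5-{[tert-butyl(dimethyl)silyl]oxy}-3-methylpenta-1,3-dien-1-yl]-1,3,2-benzodioxaborole | CC(C)(C)[Si](C)(C)OC/C=C(C)/C=C/B1Oc2ccccc2O1 | intermediate (not isolated)
5 | (5R)-5-[(1E,3E)-5-{[tert-butyl(dimethyl)silyl]oxy}-3-methylpenta-1,3-dien-1-yl]-4,4-dimethylcyclohex-2-en-1-one | CC(C)(C)[Si](C)(C)OC/C=C(C)/C=C/[C@H]1CC(=O)C=CC1(C)C | intermediate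
6 | lithium (3S)-3-[(1E,3E)-5-{[tert-butyl(dimethyl)silyl]oxy}-3-methylpenta-1,3-dien-1-yl]-4,4-dimethylcyclohexa-1,5-dien-1-olate | [Li+].CC(C)(C)[Si](C)(C)OC/C=C(C)/C=C/[C@H]1C=C([O-])C=CC1(C)C | intermediate (not isolated)
7 | (5S,6RS)-5-[(1E,3E)-5-{[tert-butyl(dimethyl)silyl]oxy}-3-methylpenta-1,3-dien-1-yl]-4,4,6-trimethylcyclohex-2-en-1-one | CC(C)(C)[Si](C)(C)OC/C=C(C)/C=C/[C@H]1C(C)C(=O)C=CC1(C)C | intermediate
8 | potassium (3R)-3-[(1E,3E)-5-{[tert-butyl(dimethyl)silyl]oxy}-3-methylpenta-1,3-dien-1-yl]-2,4,4-trimethylcyclohexa-1,5-dien-1-olate | [K+].CC(C)(C)[Si](C)(C)OC/C=C(C)/C=C/[C@H]1C(C)=C([O-])C=CC1(C)C | intermediate (not isolated)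
9 | (3R)-3-[(1E,3E)-5-{[tert-butyl(dimethyl)silyl]oxy}-3-methylpenta-1,3-dien-1-yl]-2,4,4-trimethylcyclohexa-1,5-dien-1-yl trifluoromethanesulfonate | CC(C)(C)[Si](C)(C)OC/C=C(C)/C=C/[C@H]1C(C)=C(OS(=O)(=O)C(F)(F)F)C=CC1(C)C | intermediate
10 | tert-butyl(dimethyl){[(2E,4E)-3-methyl-5-[(1S)-2,6,6-trimethylcyclohexa-2,4-dien-1-yl]penta-2,4-dien-1-yl]oxy}silane | CC(C)(C)[Si](C)(C)OC/C=C(C)/C=C/[C@H]1C(C)=CC=CC1(C)C | intermediate
11 | (2E,4E)-3-methyl-5-[(1S)-2,6,6-trimethylcyclohexa-2,4-dien-1-yl]penta-2,4-dien-1-ol | OC/C=C(C)/C=C/[C@H]1C(C)=CC=CC1(C)C | intermediate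
12 | {(2E,4E)-3-methyl-5-[(1S)-2,6,6-trimethylcyclohexa-2,4-dien-1-yl]penta-2,4-dien-1-yl}(triphenyl)phosphonium bromide | [Br-].c1ccccc1[P+](c1ccccc1)(c1ccccc1)C/C=C(C)/C=C/[C@H]1C(C)=CC=CC1(C)C | intermediate
13 | (2E,4E,6E)-2,7-dimethylocta-2,4,6-trienedial | O=C/C(C)=C/C=C/C=C(C)/C=O | starting material
14 | {(2E,4E)-3-methyl-5-[(1S)-2,6,6-trimethylcyclohexa-2,4-dien-1-yl]penta-2,4-dien-1-ylidene}(triphenyl)-λ5-phosphane | c1ccccc1P(c1ccccc1)(c1ccccc1)=C/C=C(C)/C=C/[C@H]1C(C)=CC=CC1(C)C | intermediate (not isolated)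
15 | (2E,4E,6E,8E,10E,12E)-2,7,11-trimethyl-13-[(1S)-2,6,6-trimethylcyclohexa-2,4-dien-1-yl]trideca-2,4,6,8,10,12-hexaenal | O=C/C(C)=C/C=C/C=C(C)/C=C/C=C(C)/C=C/[C@H]1C(C)=CC=CC1(C)C | intermediate
16 | (2E,4E,6E,8E,10E,12E)-2,7,11-trimethyl-13-[(1S)-2,6,6-trimethylcyclohexa-2,4-dien-1-yl]trideca-2,4,6,8,10,12-hexaen-1-ol | OC/C(C)=C/C=C/C=C(C)/C=C/C=C(C)/C=C/[C@H]1C(C)=CC=CC1(C)C | intermediate
17 | {(2E,4E,6E,8E,10E,12E)-2,7,11-trimethyl-13-[(1S)-2,6,6-trimethylcyclohexa-2,4-dien-1-yl]trideca-2,4,6,8,10,12-hexaen-1-yl}(triphenyl)phosphonium bromide | [Br-].c1ccccc1[P+](c1ccccc1)(c1ccccc1)C/C(C)=C/C=C/C=C(C)/C=C/C=C(C)/C=C/[C@H]1C(C)=CC=CC1(C)C | intermediate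
18 | (4R,6R)-4-hydroxy-2,2,6-trimethylcyclohexan-1-one | C[C@@H]1C[C@@H](O)CC(C)(C)C1=O | starting material
19 | (4R,6R)-2,2,6-trimethyl-4-[(triethylsilyl)oxy]cyclohexan-1-one | C[C@@H]1C[C@@H](O[Si](CC)(CC)CC)CC(C)(C)C1=O | intermediate
20 | lithium (4R)-2,6,6-trimethyl-4-[(triethylsilyl)oxy]cyclohex-1-en-1-olate | [Li+].CC1=C([O-])C(C)(C)C[C@H](O[Si](CC)(CC)CC)C1 | intermediate (not isolated)
21 | (4R)-2,6,6-trimethyl-4-[(triethylsilyl)oxy]cyclohex-1-en-1-yl trifluoromethanesulfonate | CC1=C(OS(=O)(=O)C(F)(F)F)C(C)(C)C[C@H](O[Si](CC)(CC)CC)C1 | intermediate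
22 | tert-butyl(dimethyl){[(2E)-3-methyl-5-{(4R)-2,6,6-trimethyl-4-[(triethylsilyl)oxy]cyclohex-1-en-1-yl}pent-2-en-4-yn-1-yl]oxy}silane | CC1=C(C#C/C(C)=C/CO[Si](C)(C)C(C)(C)C)C(C)(C)C[C@H](O[Si](CC)(CC)CC)C1 | intermediate
23 | (1R)-4-[(3E)-5-{[tert-butyl(dimethyl)silyl]oxy}-3-methylpent-3-en-1-yn-1-yl]-3,5,5-trimethylcyclohex-3-en-1-ol | CC1=C(C#C/C(C)=C/CO[Si](C)(C)C(C)(C)C)C(C)(C)C[C@H](O)C1 | intermediate
24 | (1S,3S,6S)-6-[(3E)-5-{[tert-butyl(dimethyl)silyl]oxy}-3-methylpent-3-en-1-yn-1-yl]-1,5,5-trimethyl-7-oxabicyclo[4.1.0]heptan-3-ol | C[C@]12C[C@@H](O)CC(C)(C)[C@@]1(C#C/C(C)=C/CO[Si](C)(C)C(C)(C)C)O2 | intermediate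
25 | (1R,4S)-1-[(3E)-5-{[tert-butyl(dimethyl)silyl]oxy}-3-methylpent-3-en-1-yn-1-yl]-2,2-dimethyl-6-methylidenecyclohexane-1,4-diol | C=C1C[C@@H](O)CC(C)(C)[C@]1(O)C#C/C(C)=C/CO[Si](C)(C)C(C)(C)C | intermediate
26 | (1R,4S)-1-[(1Z,3E)-2-[benzyl(dimethyl)silyl]-5-{[tert-butyl(dimethyl)silyl]oxy}-3-methylpenta-1,3-dien-1-yl]-2,2-dimethyl-6-methylidenecyclohexane-1,4-diol | C=C1C[C@@H](O)CC(C)(C)[C@]1(O)/C=C(/C(C)=C/CO[Si](C)(C)C(C)(C)C)[Si](C)(C)Cc1ccccc1 | intermediate
27 | (5R,8S)-3-[(2E)-4-hydroxybut-2-en-2-yl]-2,2,6,6-tetramethyl-10-methylidene-1-oxa-2-silaspiro[4.5]dec-3-en-8-ol | C=C1C[C@@H](O)CC(C)(C)[C@@]12O[Si](C)(C)C(/C(C)=C/CO)=C2 | intermediate (not isolated)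
28 | (3E)-1-[(1R,4S)-1,4-dihydroxy-2,2-dimethyl-6-methylidenecyclohexyl]-5-hydroxy-3-methylpent-3-en-2-one | C=C1C[C@@H](O)CC(C)(C)[C@]1(O)CC(=O)/C(C)=C/CO | intermediate
29 | (2E)-5-[(1R,4S)-1,4-dihydroxy-2,2-dimethyl-6-methylidenecyclohexyl]-3-methyl-4-oxopent-2-enal | C=C1C[C@@H](O)CC(C)(C)[C@]1(O)CC(=O)/C(C)=C/C=O | intermediate
30 | {(2E,4E,6E,8E,10E,12E)-2,7,11-trimethyl-13-[(1S)-2,6,6-trimethylcyclohexa-2,4-dien-1-yl]trideca-2,4,6,8,10,12-hexaen-1-ylidene}(triphenyl)-λ5-phosphane | c1ccccc1P(c1ccccc1)(c1ccccc1)=C/C(C)=C/C=C/C=C(C)/C=C/C=C(C)/C=C/[C@H]1C(C)=CC=CC1(C)C | intermediate (not isolated)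
31 | (3S,6R,6'S)-3,6-dihydroxy-5,18,2',3'-tetradehydro-5,6,7,8-tetrahydro-β,ε-caroten-8-one, i.e. (3E,5E,7E,9E,11E,13E,15E,17E)-1-[(1R,4S)-1,4-dihydroxy-2,2-dimethyl-6-methylidenecyclohexyl]-3,7,12,16-tetramethyl-18-[(1S)-2,6,6-trimethylcyclohexa-2,4-dien-1-yl]octadeca-3,5,7,9,11,13,15,17-octaen-2-one (CNP0261423.1) | C=C1C[C@@H](O)CC(C)(C)[C@]1(O)CC(=O)/C(C)=C/C=C/C(C)=C/C=C/C=C(C)/C=C/C=C(C)/C=C/[C@H]1C(C)=CC=CC1(C)C | target

## Step count and least certain steps

Total step count: 20. Longest linear sequence: 11 steps (steps 1–10 and 20); the left-hand branch from 18 is 10 steps (steps 11–20).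

Step 2 (key step). What may go wrong: slow migratory insertion at the β-carbon next to the quaternary C1', so that protodeboronation of the dienylboron reagent outruns addition, or insufficient discrimination between the two faces of the dienone. The fallback sets out from 2 and 3 and comes back at 5. It makes the C6'–C7' bond without asymmetric induction and introduces enantiopurity afterwards by a catalyst-controlled reduction. Hydrozirconation of 2, transmetalation to copper and 1,4-addition to 3 would give the racemic enone F1. Corey–Bakshi–Shibata reduction with one oxazaborolidine enantiomer should fix the new carbinol as 1R in both enantiomers and so turn them into the diastereomeric (1R,5R)-allylic alcohol F2 and (1R,5S)-allylic alcohol F3, separable by chromatography. Oxidation of F2 with MnO2 returns to 5.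

Step 5. What may go wrong: re-addition of palladium hydride to the new ring diene and migration of the double bonds into conjugation with the chain, which would erase C6'. The fallback sets out from 7 and comes back at 10 without any metal hydride. Condensation of 7 with tosylhydrazide would give the tosylhydrazone F4. A Shapiro reaction (LDA, 2.2 equiv, THF, −78 to 0 °C, then water) deprotonates at nitrogen and at C5', expels sulfinate and dinitrogen, and gives the C4' vinyl-lithium, whose protonation should deliver 10.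

Step 16. What may go wrong: proton removal from ring C4 in place of the methyl C18 (endocyclic isomer), SN2'-type attack on the propargylic C6–O bond, or metalation at C11. The fallback sets out from 23 and comes back at 25, bypassing the epoxide. A Schenck ene reaction of 23 with singlet oxygen (O2, tetraphenylporphyrin, hν, CH2Cl2, −20 °C) can place oxygen only on C6, because the only allylic hydrogens of the tetrasubstituted alkene (on C18 and C4) are attached to C5, and methyl hydrogens are normally abstracted in preference to ring methylene ones. Hydrogen bonding of the incoming oxygen to the C3 hydroxyl in a non-polar solvent should favour the cis face. The hydroperoxide F5 would be reduced with PPh3 to 25.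

Step 18. What may go wrong: nucleophilic epoxidation of the emerging C9=C10 enone by hydroperoxide anion, or retro-aldol cleavage of the tertiary ketol in the fluoride/bicarbonate medium. The fallback sets out from 25 and comes back at 28 without silicon or peroxide. π-Acid-catalysed hydration of the alkyne (Ph3PAuNTf2, wet dioxane, rt) should add water at C8, the alkyne carbon conjugated to C9=C10 and remote from the electron-withdrawing carbinol, to give the silyl-protected ketol F6. Buffered desilylation (TBAF/AcOH, THF, 0 °C) would then give 28.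

Step 20. What may go wrong: erosion of E selectivity at C11=C12, conjugate addition of the ylide at C10 of the ene-dione, or base-induced retro-aldol and dehydration of the ketol. The fallback sets out from 28 and 15 and comes back at 31 with the polarity of the union reversed. Selective bromination of the primary allylic hydroxyl of 28 (CBr4, PPh3, CH2Cl2, 0 °C) would give the allylic bromide F7. A Michaelis–Arbuzov reaction with triethyl phosphite would convert it into the phosphonate F8. A Horner–Wadsworth–Emmons reaction of F8 with aldehyde 15 under Masamune–Roush conditions (LiCl, DBU, MeCN/THF) should give 31 with high E selectivity under weakly basic conditions.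

## Further compounds

F1 | step 2 | rac-5-[(1E,3E)-5-{[tert-butyl(dimethyl)silyl]oxy}-3-methylpenta-1,3-dien-1-yl]-4,4-dimethylcyclohex-2-en-1-one | CC(C)(C)[Si](C)(C)OC/C=C(C)/C=C/C1CC(=O)C=CC1(C)C
F2 | step 2 | (1R,5R)-5-[(1E,3E)-5-{[tert-butyl(dimethyl)silyl]oxy}-3-methylpenta-1,3-dien-1-yl]-4,4-dimethylcyclohex-2-en-1-ol | CC(C)(C)[Si](C)(C)OC/C=C(C)/C=C/[C@H]1C[C@@H](O)C=CC1(C)C
F3 | step 2 | (1R,5S)-5-[(1E,3E)-5-{[tert-butyl(dimethyl)silyl]oxy}-3-methylpenta-1,3-dien-1-yl]-4,4-dimethylcyclohex-2-en-1-ol | CC(C)(C)[Si](C)(C)OC/C=C(C)/C=C/[C@@H]1C[C@@H](O)C=CC1(C)C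
F4 | step 5 | N'-[(5S,6RS)-5-[(1E,3E)-5-{[tert-butyl(dimethyl)silyl]oxy}-3-methylpenta-1,3-dien-1-yl]-4,4,6-trimethylcyclohex-2-en-1-ylidene]-4-methylbenzenesulfonohydrazide | CC(C)(C)[Si](C)(C)OC/C=C(C)/C=C/[C@H]1C(C)C(=NNS(=O)(=O)c2ccc(C)cc2)C=CC1(C)C
F5 | step 16 | (1S,4R)-4-[(3E)-5-{[tert-butyl(dimethyl)silyl]oxy}-3-methylpent-3-en-1-yn-1-yl]-4-hydroperoxy-3,3-dimethyl-5-methylidenecyclohexan-1-ol | C=C1C[C@@H](O)CC(C)(C)[C@]1(OO)C#C/C(C)=C/CO[Si](C)(C)C(C)(C)C
F6 | step 18 | (3E)-5-{[tert-butyl(dimethyl)silyl]oxy}-1-[(1R,4S)-1,4-dihydroxy-2,2-dimethyl-6-methylidenecyclohexyl]-3-methylpent-3-en-2-one | C=C1C[C@@H](O)CC(C)(C)[C@]1(O)CC(=O)/C(C)=C/CO[Si](C)(C)C(C)(C)C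
F7 | step 20 | (3E)-5-bromo-1-[(1R,4S)-1,4-dihydroxy-2,2-dimethyl-6-methylidenecyclohexyl]-3-methylpent-3-en-2-one | C=C1C[C@@H](O)CC(C)(C)[C@]1(O)CC(=O)/C(C)=C/CBr
F8 | step 20 | diethyl {(2E)-5-[(1R,4S)-1,4-dihydroxy-2,2-dimethyl-6-methylidenecyclohexyl]-3-methyl-4-oxopent-2-en-1-yl}phosphonate | C=C1C[C@@H](O)CC(C)(C)[C@]1(O)CC(=O)/C(C)=C/CP(=O)(OCC)OCC
A1 | alternative 1 | (R)-α-ionone, (3E)-4-[(1R)-2,6,6-trimethylcyclohex-2-en-1-yl]but-3-en-2-one | CC(=O)/C=C/[C@H]1C(C)=CCCC1(C)C
A2 | alternative 1 | (3E)-4-[(1S)-2,6,6-trimethylcyclohexa-2,4-dien-1-yl]but-3-en-2-one | CC(=O)/C=C/[C@H]1C(C)=CC=CC1(C)C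
A3 | alternative 2 | (2E,4Z)-3,7-dimethylocta-2,4,6-trienal | O=C/C=C(C)/C=C\C=C(C)C
A4 | alternative 2 | rac-2,6,6-trimethylcyclohexa-2,4-diene-1-carbaldehyde | O=CC1C(C)=CC=CC1(C)C
A5 | alternative 3 | safranal, 2,6,6-trimethylcyclohexa-1,3-diene-1-carbaldehyde | CC1=C(C=O)C(C)(C)CC=C1
A6 | alternative 3 | rac-6,7,7-trimethyl-2,3-dioxabicyclo[2.2.2]oct-5-ene-1-carbaldehyde | O=CC12OOC(C=C1C)CC2(C)C
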